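Take the charge of Q as the unit: every amount below is a fraction of it, and each flask starts at one. In that unit the dispute is whether a larger charge falls more slowly.

| flask | Q | E | remark | time |
|---|---|---|---|---|
| alpha | 1.2 M | 180 mM (held) | run made earlier |  |
| noon | 2.5 M | 180 mM (held) |  | 80 min |
| dawn | 2.5 M | 180 mM (held) |  | 120 min |
| spring | 2.5 M | 180 mM (held) |  | 180 min |

alpha run (percent of the Q charged)

| time / min | J / % | X / % | D / % | Q / % | Z / % |
|---|---|---|---|---|---|
| 0.667 | 0.1 | 0 | 0 | 97.9 | 1.7 |
| 1.33 | 0.2 | 0 | 1.2 | 97.2 | 3.6 |
| 3.00 | 0.3 | 0 | 3.4 | 93.9 | 2.8 |
| 8.00 | 0 | 0.3 | 11.3 | 83.8 | 2.9 |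

(each reading ± 0.5 percentage points)

- the analysis behind the earlier runs scatters by 0.5 percentage points, standard deviation
- at the start none of E is in solution

- which of these there is most of at the end, counted by the Q in it, noon (D / J / Z / Q)
- which of these there is most of at the end, counted by the Q in it, dawn (D / J / Z / Q)
- which of these there is most of at the end, counted by the Q in it, spring (D / J / Z / Q)
- amount of the one of these that there is most of at the end, in percent of the Q charged, noon
- amount of the one of these that there is most of at the end, in percent of the Q charged, dawn
- amount of the one of these that there is most of at the end, in percent of the Q charged, spring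

At 8.00 min the alpha run has D at 11.3 % and Z at 2.9 %, so D looks like the end of the line, and the argument is over how fast Q goes.

The first speaker says each piece of Q goes on its own, a pseudo-first-order decay, so the same fraction of what stands goes each minute, whatever the charge. The last alpha reading, 83.8 % of Q left, gives 0.0221 /min: this is the fractional decay constant, the natural log of one over the fraction left, divided by the time. It is a reading, carrying the scatter of 0.5 percentage points. So she leaves 17.1 % of Q in noon and 7.06 % in dawn.

The second speaker says E hands over a fixed amount per minute, so the loss is a straight line. In the alpha run that line falls by 0.0203 /min of the charge. But the charge in noon is 2.5 M against 1.2 M, so the same amount per minute is 0.009744 /min of it. He leaves 22.2 % of Q in noon and no Q after 103 min, which is earlier than the end of dawn.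

The alpha run can't part them: at 3.00 min the line stands at 93.9 % and the curve at 93.6 %, a gap of 0.34 points, smaller than the scatter. Dawn is the test, since she keeps Q there and he keeps none.

The forecast calls the order unresolved, has her constant of 0.022 among its cases, and writes “In all cases D dominates”. It names D for noon, D for dawn and D for spring, at 77 % (66 % to 85 %), 88 % (76 % to 96 %) and 93 % (80 % to 99 %). At noon that is 5.9 points below what her Q left would allow.

The simulation puts D first in noon, dawn and spring, at 79.8 %, 90.6 % and 96.4 %, inside the forecast's ranges. Q stands at 18.3 % in noon and 7.73 % in dawn, against her 17.1 % and 7.06 %, so dawn keeps Q as she said, and in noon her figure lies closer to the flask than his. His line remains as good as her curve over the alpha readings, up to 8.00 min.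

    X + G → L + J (k = 0.210 /M/min)
    Q + G → L + Z (k = 0.120 /M/min)
    E ⇌ G, rate k3*(csat - [G]) (kL = 9.70 /min)
    Z + G → L + X (k = 0.0380 /M/min)
    Z → D (k = 0.480 /min)

In spring at 29.3 min, G has a half-life of 4.3 min by the step from Q + G to L + Z, while the transfer from E closes half of any gap in G in 0.0715 min, far faster, and at 90.0 min G stands at 99.5 % of saturation. The half-life of Q by that step in spring at 180 min is 32 min, her constant gives 31.4 min, and carried to spring it leaves 1.87 % of Q against 2.12 %.

The runs are simulated with made-up constants.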